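## Retrosynthetic overview

- The target is reached from a tris-benzyl naphthol by O-methylation of the C8'–OH and hydrogenolysis of the three benzyl ethers.
- The methoxy-bearing naphthalene ring (C5'–C8') is disconnected at C8'–C8a'. It is grown by 6π-electrocyclisation of an aryl-vinylketene made from a 4-aryl-3-butenoic acid. The strategy rests on the 1,2,4-trisubstituted benzene ring: its only free carbon ortho to the side chain becomes C8a', and the ketene carbon becomes C8', the one oxygen that must be methylated.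
- The butenoic acid comes from a Wittig reaction on the 4-(4-benzyloxy-3-formylphenyl)tetralone, which arises by BBr3 cleavage and tri-benzylation of a methyl-ether/ketal precursor.
- The C4 stereocentre is set by Ir-catalysed asymmetric hydrogenation of a 1-aryl-3,4-dihydronaphthalene ketal. That alkene comes from Suzuki coupling of an alkenyl triflate, made from 5,6-dimethoxy-1-tetralone by aromatisation, para-oxidative ketalisation and reductive triflation, which moves the carbonyl to the carbon peri to oxygen.
- Ring order: the tetralone bicycle comes with the starting tetralone, the benzene ring with the boronic acid, and the second naphthalene ring is closed last.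

Key step: step 9

Remark: the target stereocentre is (S). The Wittig step is expected to give mainly the E acid, so the E isomer is the isolated precursor and the Z geometry needed for ring closure arises in the flask.

## Route

Step 1
Reactants: 1 5,6-dimethoxy-3,4-dihydronaphthalen-1(2H)-one
Product: 3 5,6-dimethoxynaphthalen-1-ol, via 2-bromo-5,6-dimethoxy-1-tetralone 2 (not isolated)
Conditions: CuBr2 (2.1 equiv), EtOAc/CHCl3, reflux; then LiBr, Li2CO3, DMF, 120 °C, argon
Reagents that add atoms: none
Why: Selective α-bromination of the aryl ketone by CuBr2 and base-induced dehydrobromination should give the naphthalenone, which tautomerises to the naphthol (bromination–dehydrobromination aromatisation of a 1-tetralone).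

Step 2
Reactants: 3 5,6-dimethoxynaphthalen-1-ol
Product: 5 4,4,5,6-tetramethoxynaphthalen-1(4H)-one, via 4,5,6-trimethoxynaphthalen-1-ol 4 (not isolated)
Conditions: PhI(OAc)2 (2.2 equiv), MeOH, 0 °C → rt; NaHCO3 work-up
Reagents that add atoms: methanol, CO
Why: Two successive hypervalent-iodine oxidations with methanol capture at the para carbon C4 should give the quinone monoketal (oxidative dearomatisation of a 1-naphthol), placing the masked carbonyl next to the peri methoxy group.

Step 3
Reactants: 5 4,4,5,6-tetramethoxynaphthalen-1(4H)-one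
Product: 7 4,4,5,6-tetramethoxy-3,4-dihydronaphthalen-1-yl trifluoromethanesulfonate, via lithium enolate 6 (not isolated)
Conditions: LiBH(s-Bu)3 (1.1 equiv), THF, −78 °C; then PhNTf2 (1.2 equiv), −78 °C → rt
Reagents that add atoms: N-phenylbis(trifluoromethanesulfonimide), O=S(=O)(N(c1ccccc1)S(=O)(=O)C(F)(F)F)C(F)(F)F
Why: Conjugate hydride delivery to the β-unsubstituted enone should give a regiodefined enolate that is O-sulfonylated in the same flask (reductive enol triflation of an enone).

Step 4
Reactants: 7 4,4,5,6-tetramethoxy-3,4-dihydronaphthalen-1-yl trifluoromethanesulfonate; 8 (3-formyl-4-methoxyphenyl)boronic acid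
Product: 9 2-methoxy-5-(4,4,5,6-tetramethoxy-3,4-dihydronaphthalen-1-yl)benzaldehyde
Conditions: Pd(PPh3)4 (5 mol %), K2CO3, DME/H2O, 80 °C
Reagents that add atoms: none
Why: Suzuki–Miyaura coupling of an alkenyl triflate with an arylboronic acid runs under basic conditions that should leave the ketal and the aldehyde untouched.

Step 5
Reactants: 9 2-methoxy-5-(4,4,5,6-tetramethoxy-3,4-dihydronaphthalen-1-yl)benzaldehyde
Product: 10 2-methoxy-5-[(1S)-4,4,5,6-tetramethoxy-1,2,3,4-tetrahydronaphthalen-1-yl]benzaldehyde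
Conditions: [Ir(cod)(L)][B(C6H3(CF3)2)4] (2 mol %; L = tBu-PHOX, the enantiomer that delivers (1S)-10), H2 (50 bar), K3PO4, CH2Cl2, rt
Reagents that add atoms: none
Why: Ir–N,P-catalysed asymmetric hydrogenation of a cyclic trisubstituted aryl alkene (1-aryl-3,4-dihydronaphthalene) sets C1 by catalyst-controlled face selection, with the ligand hand chosen by a trial run to give (S); solid K3PO4 buffers the acidic iridium hydride so that the ketal should not lose methanol.

Step 6
Reactants: 10 2-methoxy-5-[(1S)-4,4,5,6-tetramethoxy-1,2,3,4-tetrahydronaphthalen-1-yl]benzaldehyde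
Product: 11 5-[(1S)-5,6-dihydroxy-4-oxo-1,2,3,4-tetrahydronaphthalen-1-yl]-2-hydroxybenzaldehyde
Conditions: BBr3 (7 equiv), CH2Cl2, −78 → 0 °C; then H2O
Reagents that add atoms: none
Why: BBr3 demethylation should cleave the three aryl methyl ethers and the dimethyl ketal in one operation, and the diarylmethine centre has no pathway for ionisation or enolisation.

Step 7
Reactants: 11 5-[(1S)-5,6-dihydroxy-4-oxo-1,2,3,4-tetrahydronaphthalen-1-yl]-2-hydroxybenzaldehyde
Product: 12 2-(benzyloxy)-5-[(1S)-5,6-bis(benzyloxy)-4-oxo-1,2,3,4-tetrahydronaphthalen-1-yl]benzaldehyde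
Conditions: BnBr (3.6 equiv), K2CO3, Bu4NI (cat.), DMF, 60 °C, argon
Reagents that add atoms: benzyl bromide, BrCc1ccccc1
Why: Williamson etherification should benzylate all three phenols, K2CO3 being too weak a base to enolise the ketone.

Step 8
Reactants: 12 2-(benzyloxy)-5-[(1S)-5,6-bis(benzyloxy)-4-oxo-1,2,3,4-tetrahydronaphthalen-1-yl]benzaldehyde; 13 (2-carboxyethyl)triphenylphosphonium bromide
Product: 14 (3E)-4-{2-(benzyloxy)-5-[(1S)-5,6-bis(benzyloxy)-4-oxo-1,2,3,4-tetrahydronaphthalen-1-yl]phenyl}but-3-enoic acid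
Conditions: 13 (1.3 equiv), NaN(SiMe3)2 (2.6 equiv), THF, −78 → 0 °C; then 12, −78 °C → rt; aq. HCl
Reagents that add atoms: none
Why: Wittig olefination with the carboxylate-bearing ylide should take the aldehyde far faster than the hindered aryl ketone and give mainly the E alkene; a minor Z isomer needs no separation because both feed the same ketene.

Step 9
Reactants: 14 (3E)-4-{2-(benzyloxy)-5-[(1S)-5,6-bis(benzyloxy)-4-oxo-1,2,3,4-tetrahydronaphthalen-1-yl]phenyl}but-3-enoic acid
Product: 19 (4S)-7,8-bis(benzyloxy)-4-[4-(benzyloxy)-8-hydroxynaphthalen-1-yl]-3,4-dihydronaphthalen-1(2H)-one, via mixed acetic anhydride 15 (not isolated), via (Z)-aryl-vinylketene 16 (not isolated), via bicyclic dienone 17 (not isolated), via naphthyl acetate 18 (not isolated)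
Conditions: Ac2O, NaOAc, 140 °C; evaporate; then K2CO3, MeOH/THF, rt
Reagents that add atoms: none
Why: Acetic anhydride should convert the acid into mixed anhydride 15, whose acidic α-CH2 allows E/Z equilibration of the styrene double bond and loss of acetate to the (Z)-aryl-vinylketene 16. The ketene C=C, the Z alkene and the aromatic bond between the side-chain carbon and the free ortho carbon then undergo a thermal disrotatory 6π-electrocyclisation that forms the C8'–C8a' bond and closes the six-membered ring as dienone 17; tautomerisation gives the naphthol, which is acetylated to 18 in the medium and set free again by K2CO3/MeOH. The closest known reaction is the classical cyclisation of 4-aryl-3-butenoic acids and Stobbe half-esters to 1-naphthyl acetates with Ac2O/NaOAc. No stereocentre is created in the product, since the sp3 carbon of 17 is lost on aromatisation, and the remote diarylmethine centre is neither enolisable nor ionisable here. The step needs closure at the one free ortho carbon, secured because the other ortho position carries the benzyloxy group, and it needs the Z geometry, reached by equilibration of 15. Because the closure is pericyclic, it does not depend on nucleophilic activation of a ring position that lies meta to the benzyloxy group.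

Step 10
Reactants: 19 (4S)-7,8-bis(benzyloxy)-4-[4-(benzyloxy)-8-hydroxynaphthalen-1-yl]-3,4-dihydronaphthalen-1(2H)-one
Product: 20 (4S)-7,8-bis(benzyloxy)-4-[4-(benzyloxy)-8-methoxynaphthalen-1-yl]-3,4-dihydronaphthalen-1(2H)-one
Conditions: MeI, K2CO3, DMF, rt
Reagents that add atoms: iodomethane, CI
Why: Williamson O-methylation acts on the only free hydroxyl group, so no selectivity question arises.

Step 11
Reactants: 20 (4S)-7,8-bis(benzyloxy)-4-[4-(benzyloxy)-8-methoxynaphthalen-1-yl]-3,4-dihydronaphthalen-1(2H)-one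
Product: 21 (4S)-7,8-dihydroxy-4-(4-hydroxy-8-methoxynaphthalen-1-yl)-3,4-dihydronaphthalen-1(2H)-one
Conditions: H2 (1 atm), Pd/C (10 % Pd), EtOAc/THF, rt
Reagents that add atoms: none
Why: Hydrogenolysis over palladium on carbon should remove the three benzyl ethers, while the methyl ether, the naphthalene and the chelated aryl ketone are expected to survive if the reaction is stopped at full debenzylation.

## Compound list

1 | 5,6-dimethoxy-3,4-dihydronaphthalen-1(2H)-one | COc1ccc2c(c1OC)CCCC2=O | starting material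
2 | 2-bromo-5,6-dimethoxy-3,4-dihydronaphthalen-1(2H)-one (racemic) | COc1ccc2c(c1OC)CCC(Br)C2=O | intermediate (not isolated)
3 | 5,6-dimethoxynaphthalen-1-ol | COc1ccc2c(O)cccc2c1OC | intermediate
4 | 4,5,6-trimethoxynaphthalen-1-ol | COc1ccc2c(O)ccc(OC)c2c1OC | intermediate (not isolated)
5 | 4,4,5,6-tetramethoxynaphthalen-1(4H)-one | COc1ccc2C(=O)C=CC(OC)(OC)c2c1OC | intermediate
6 | lithium 4,4,5,6-tetramethoxy-3,4-dihydronaphthalen-1-olate | COc1ccc2C([O-])=CCC(OC)(OC)c2c1OC.[Li+] | intermediate (not isolated)
7 | 4,4,5,6-tetramethoxy-3,4-dihydronaphthalen-1-yl trifluoromethanesulfonate | COc1ccc2C(OS(=O)(=O)C(F)(F)F)=CCC(OC)(OC)c2c1OC | intermediate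
8 | (3-formyl-4-methoxyphenyl)boronic acid | COc1ccc(B(O)O)cc1C=O | starting material
9 | 2-methoxy-5-(4,4,5,6-tetramethoxy-3,4-dihydronaphthalen-1-yl)benzaldehyde | COc1ccc(C2=CCC(OC)(OC)c3c2ccc(OC)c3OC)cc1C=O | intermediate
10 | 2-methoxy-5-[(1S)-4,4,5,6-tetramethoxy-1,2,3,4-tetrahydronaphthalen-1-yl]benzaldehyde | COc1ccc([C@@H]2CCC(OC)(OC)c3c2ccc(OC)c3OC)cc1C=O | intermediate
11 | 5-[(1S)-5,6-dihydroxy-4-oxo-1,2,3,4-tetrahydronaphthalen-1-yl]-2-hydroxybenzaldehyde | O=Cc1cc([C@@H]2CCC(=O)c3c2ccc(O)c3O)ccc1O | intermediate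
12 | 2-(benzyloxy)-5-[(1S)-5,6-bis(benzyloxy)-4-oxo-1,2,3,4-tetrahydronaphthalen-1-yl]benzaldehyde | O=Cc1cc([C@@H]2CCC(=O)c3c2ccc(OCc2ccccc2)c3OCc2ccccc2)ccc1OCc1ccccc1 | intermediate
13 | (2-carboxyethyl)triphenylphosphonium bromide | OC(=O)CC[P+](c1ccccc1)(c1ccccc1)c1ccccc1.[Br-] | starting material
14 | (3E)-4-{2-(benzyloxy)-5-[(1S)-5,6-bis(benzyloxy)-4-oxo-1,2,3,4-tetrahydronaphthalen-1-yl]phenyl}but-3-enoic acid | OC(=O)C/C=C/c1cc([C@@H]2CCC(=O)c3c2ccc(OCc2ccccc2)c3OCc2ccccc2)ccc1OCc1ccccc1 | intermediate
15 | acetic (3E)-4-{2-(benzyloxy)-5-[(1S)-5,6-bis(benzyloxy)-4-oxo-1,2,3,4-tetrahydronaphthalen-1-yl]phenyl}but-3-enoic anhydride | CC(=O)OC(=O)C/C=C/c1cc([C@@H]2CCC(=O)c3c2ccc(OCc2ccccc2)c3OCc2ccccc2)ccc1OCc1ccccc1 | intermediate (not isolated)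
16 | (4S)-7,8-bis(benzyloxy)-4-{4-(benzyloxy)-3-[(1Z)-4-oxobuta-1,3-dien-1-yl]phenyl}-3,4-dihydronaphthalen-1(2H)-one | O=C=C/C=C\c1cc([C@@H]2CCC(=O)c3c2ccc(OCc2ccccc2)c3OCc2ccccc2)ccc1OCc1ccccc1 | intermediate (not isolated)
17 | (4S)-7,8-bis(benzyloxy)-4-[4-(benzyloxy)-8-oxo-8,8a-dihydronaphthalen-1-yl]-3,4-dihydronaphthalen-1(2H)-one (either configuration at C8a') | O=C1C=CC=C2C(OCc3ccccc3)=CC=C([C@@H]3CCC(=O)c4c3ccc(OCc3ccccc3)c4OCc3ccccc3)C12 | intermediate (not isolated)
18 | 5-(benzyloxy)-8-[(1S)-5,6-bis(benzyloxy)-4-oxo-1,2,3,4-tetrahydronaphthalen-1-yl]naphthalen-1-yl acetate | CC(=O)Oc1cccc2c(OCc3ccccc3)ccc([C@@H]3CCC(=O)c4c3ccc(OCc3ccccc3)c4OCc3ccccc3)c12 | intermediate (not isolated)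
19 | (4S)-7,8-bis(benzyloxy)-4-[4-(benzyloxy)-8-hydroxynaphthalen-1-yl]-3,4-dihydronaphthalen-1(2H)-one | Oc1cccc2c(OCc3ccccc3)ccc([C@@H]3CCC(=O)c4c3ccc(OCc3ccccc3)c4OCc3ccccc3)c12 | intermediate
20 | (4S)-7,8-bis(benzyloxy)-4-[4-(benzyloxy)-8-methoxynaphthalen-1-yl]-3,4-dihydronaphthalen-1(2H)-one | COc1cccc2c(OCc3ccccc3)ccc([C@@H]3CCC(=O)c4c3ccc(OCc3ccccc3)c4OCc3ccccc3)c12 | intermediate
21 | (4S)-7,8-dihydroxy-4-(4-hydroxy-8-methoxynaphthalen-1-yl)-3,4-dihydronaphthalen-1(2H)-one | COc1cccc2c(O)ccc([C@@H]3CCC(=O)c4c3ccc(O)c4O)c12 | target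

## Step count

Total step count: 11. Longest linear sequence: 11 steps (1 to 21); 8 and 13 are purchased.

## Steps most likely to fail

**Step 9.** The E to Z equilibration may be slower than oligomerisation of the ketene. Ring closure may also be retarded by crowding at the carbon next to the tetralonyl-bearing position. The fallback sets out from 12.
- Nozaki–Hiyama–Kishi vinylation (vinyl bromide, CrCl2, NiCl2 cat., DMF, rt) is selective for the aldehyde over the ketone and should give the 1-arylprop-2-en-1-ol F1 as a mixture of carbinol epimers.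
- Acetylation (Ac2O, DMAP, pyridine) should give the allylic acetate F2.
- Palladium-catalysed cyclocarbonylation (PdCl2(PPh3)2 cat., CO 60 atm, Ac2O, NEt3, toluene, 160 °C) proceeds through a π-allylpalladium species that inserts CO. This builds the same 4-aryl-3-butenoyl unit with free interconversion of the alkene geometry and closes it to the naphthyl acetate.
- The fallback comes back to the route at 18, which is methanolysed to 19 as in step 9.

**Step 5.** Acid-promoted loss of methanol from the homoallylic ketal, with aromatisation, may compete. Facial discrimination by the catalyst may also be insufficient. The fallback sets out from 9.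
- Neutral heterogeneous hydrogenation (H2 1 atm, Pd/C, EtOAc with NEt3) should give the racemic ketal aldehyde F3.
- Preparative chromatography on a chiral stationary phase (supercritical CO2/MeOH) separates it, leaving the (R)-enantiomer F4 aside.
- The fallback comes back to the route at 10.

**Step 3.** Hydride may add to the carbonyl carbon instead of the β-carbon, giving 1,2-reduction. The fallback sets out from 5.
- Hydrogenation of the enone double bond (H2 1 atm, Pd/C, EtOAc, trace NEt3) should give the saturated ketal ketone F5.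
- Enolisation with KN(SiMe3)2 (THF, −78 °C) and trapping with PhNTf2 then gives the triflate.
- The fallback comes back to the route at 7.

## Further compounds

F1 | step 9 | (4S)-7,8-bis(benzyloxy)-4-[4-(benzyloxy)-3-(1-hydroxyprop-2-en-1-yl)phenyl]-3,4-dihydronaphthalen-1(2H)-one (carbinol epimers) | C=CC(O)c1cc([C@@H]2CCC(=O)c3c2ccc(OCc2ccccc2)c3OCc2ccccc2)ccc1OCc1ccccc1
F2 | step 9 | 1-{2-(benzyloxy)-5-[(1S)-5,6-bis(benzyloxy)-4-oxo-1,2,3,4-tetrahydronaphthalen-1-yl]phenyl}prop-2-en-1-yl acetate (carbinol epimers) | C=CC(OC(C)=O)c1cc([C@@H]2CCC(=O)c3c2ccc(OCc2ccccc2)c3OCc2ccccc2)ccc1OCc1ccccc1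
F3 | step 5 | racemic 2-methoxy-5-(4,4,5,6-tetramethoxy-1,2,3,4-tetrahydronaphthalen-1-yl)benzaldehyde | COc1ccc(C2CCC(OC)(OC)c3c2ccc(OC)c3OC)cc1C=O
F4 | step 5 | 2-methoxy-5-[(1R)-4,4,5,6-tetramethoxy-1,2,3,4-tetrahydronaphthalen-1-yl]benzaldehyde | COc1ccc([C@H]2CCC(OC)(OC)c3c2ccc(OC)c3OC)cc1C=O
F5 | step 3 | 4,4,5,6-tetramethoxy-3,4-dihydronaphthalen-1(2H)-one | COc1ccc2C(=O)CCC(OC)(OC)c2c1OC
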